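**Retrosynthetic overview**

1. Feature used: in the cyclopentenone ring (C5–C6–C7–C8–C9), C9 carries OH and an acetyl group and is bonded to spiro C5. This C9(OH)–C(=O)CH3 unit is the acyloin (α-ketol) shift isomer of a six-membered 10-hydroxy-10-methyl-6,9-dione in which the acetyl carbon is still ring atom C10. The five-membered ring can therefore be made last by contracting a ring that still holds all six carbons of a trimethylhydroquinone.
2. Disconnections: 15 ⇒ α-ketol 14 (C5 returned from C9 to C10) ⇒ enol ether 12 (C10–OH removed) ⇒ phenol 11 (C5–O1 opened, rearomatised) ⇒ bromoarene 8 + (3S)-isophytol 4 (aryl–CH2, B-alkyl Suzuki) ⇒ trimethylhydroquinone 5 and natural phytol 1.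
3. Ring order: benzene ring (bought) → tetrahydrofuran by ortho-spiroetherification (step 9) → cyclopentenone by six-to-five ring contraction (step 10).
4. Stereocentres: C4′/C8′ are bought with phytol; C2 is set by reagent-controlled epoxidation; C5 is set by a chiral iodine(III) reagent, because C2 (CH3 versus CH2R) cannot bias the ring faces; C9 is relayed from C5 through transient C10 in the key step.

Key step: step 10

Remark on the chemistry: the SMILES is read as (2S,5R,9S) with a (4R,8R) side chain; C2 then has the opposite sense to C2 of natural (2R)-α-tocopherol, so vitamin E and its quinone are not usable and C2 is built from natural phytol.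
Remark on the chemistry: the sense of induction of the chiral iodane in step 9 is assumed to be that of the (R,R) reagent as written; the (S,S) antipode is equally accessible if the first run shows the opposite sense. The parent iodoarene is made from 2-iodoresorcinol, a lactate ester and 2,4,6-trimethylaniline and is recovered after use.

**Step 1**
Reactants: 1 (2E,7R,11R)-3,7,11,15-tetramethylhexadec-2-en-1-ol (natural phytol)
Product: 2 [(2S,3S)-3-methyl-3-[(4R,8R)-4,8,12-trimethyltridecyl]oxiran-2-yl]methanol
Conditions: Ti(OiPr)4 (10 mol %), L-(+)-diethyl tartrate (12 mol %), t-BuOOH, 4 Å MS, CH2Cl2, −20 °C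
Reagents that add atoms: tert-butyl hydroperoxide, CC(C)(C)OO
Why: Katsuki–Sharpless asymmetric epoxidation of an (E)-trisubstituted allylic alcohol, in which L-(+)-tartrate delivers oxygen to the face that gives the (2S,3S) epoxide (as with geraniol), so the future C2 of the target is set under reagent control while the remote 7R,11R centres are spectators.

**Step 2**
Reactants: 2 [(2S,3S)-3-methyl-3-[(4R,8R)-4,8,12-trimethyltridecyl]oxiran-2-yl]methanol
Product: 3 (2R,3S)-2-(iodomethyl)-3-methyl-3-[(4R,8R)-4,8,12-trimethyltridecyl]oxirane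
Conditions: I2, PPh3, imidazole, Et2O/MeCN, 0 °C
Reagents that add atoms: iodine, II
Why: Appel-type iodination of the primary alcohol under neutral conditions, which leaves the epoxide and both of its stereocentres untouched (the 2R descriptor is a CIP rank change only).

**Step 3**
Reactants: 3 (2R,3S)-2-(iodomethyl)-3-methyl-3-[(4R,8R)-4,8,12-trimethyltridecyl]oxirane
Product: 4 (3S,7R,11R)-3,7,11,15-tetramethylhexadec-1-en-3-ol ((3S)-isophytol)
Conditions: Zn dust, AcOH, MeOH, 0 °C → rt
Reagents that add atoms: none
Why: Zinc inserts into the C–I bond and the organozinc opens the neighbouring epoxide by β-elimination (reductive opening of a 2,3-epoxy iodide), which gives the tertiary allylic alcohol with the C3–O bond, and hence the configuration, intact.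

**Step 4**
Reactants: 5 2,3,5-trimethylbenzene-1,4-diol (trimethylhydroquinone)
Product: 6 4-(benzyloxy)-2,3,6-trimethylphenol
Conditions: BnBr (1.0 equiv), K2CO3, acetone, reflux, Ar
Reagents that add atoms: benzyl bromide, BrCc1ccccc1
Why: Williamson etherification in which the hydroxyl next to the unsubstituted ring position (one ortho methyl) should react faster than the hydroxyl between two methyl groups, with one equivalent of halide limiting bis-alkylation.

**Step 5**
Reactants: 6 4-(benzyloxy)-2,3,6-trimethylphenol
Product: 7 1-(benzyloxy)-4-methoxy-2,3,5-trimethylbenzene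
Conditions: NaH, MeI, DMF, 0 °C → rt
Reagents that add atoms: iodomethane, CI
Why: Williamson methylation of the remaining hindered phenoxide with the smallest electrophile.

**Step 6**
Reactants: 7 1-(benzyloxy)-4-methoxy-2,3,5-trimethylbenzene
Product: 8 1-(benzyloxy)-2-bromo-4-methoxy-3,5,6-trimethylbenzene
Conditions: NBS, MeCN, 0 °C → rt, dark
Reagents that add atoms: N-bromosuccinimide, O=C1CCC(=O)N1Br
Why: Electrophilic aromatic bromination at the only free ring position, activated by the ortho benzyloxy group, with a polar solvent in the dark to avoid benzylic bromination.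

**Step 7**
Reactants: 4 (3S,7R,11R)-3,7,11,15-tetramethylhexadec-1-en-3-ol; 8 1-(benzyloxy)-2-bromo-4-methoxy-3,5,6-trimethylbenzene
Product: 10 (3S,7R,11R)-1-[2-(benzyloxy)-5-methoxy-3,4,6-trimethylphenyl]-3,7,11,15-tetramethylhexadecan-3-ol, via B-alkyl-9-BBN 9 (not isolated)
Conditions: 9-BBN, THF, 0 °C → rt; then 8, Pd(OAc)2 (5 mol %), SPhos (10 mol %), aq K3PO4, THF, 65 °C
Reagents that add atoms: none
Why: Anti-Markovnikov hydroboration of the vinyl group followed by B-alkyl Suzuki–Miyaura coupling, for which SPhos-ligated palladium tolerates di-ortho-substituted electron-rich bromides; no stereocentre is touched and the tertiary alcohol needs no protection.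

**Step 8**
Reactants: 10 (3S,7R,11R)-1-[2-(benzyloxy)-5-methoxy-3,4,6-trimethylphenyl]-3,7,11,15-tetramethylhexadecan-3-ol
Product: 11 2-[(3S,7R,11R)-3-hydroxy-3,7,11,15-tetramethylhexadecyl]-4-methoxy-3,5,6-trimethylphenol
Conditions: H2 (1 atm), 10 % Pd/C, EtOAc, rt
Reagents that add atoms: none
Why: Hydrogenolysis of the aryl benzyl ether under neutral conditions, which avoids acid-induced cyclisation of the phenol onto the tertiary alcohol (chroman formation with loss of C2 integrity).

**Step 9**
Reactants: 11 2-[(3S,7R,11R)-3-hydroxy-3,7,11,15-tetramethylhexadecyl]-4-methoxy-3,5,6-trimethylphenol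
Product: 12 (2S,5R)-9-methoxy-2,7,8,10-tetramethyl-2-[(4R,8R)-4,8,12-trimethyltridecyl]-1-oxaspiro[4.5]deca-7,9-dien-6-one
Conditions: pre-formed (R,R)-ArI(OAc)2 [Ar = 2,6-bis(1-(mesitylcarbamoyl)ethoxy)phenyl] (1.1 equiv, no free peracid), CH2Cl2, −40 → −20 °C
Reagents that add atoms: none
Why: Proposed new method: the phenol exchanges onto the chiral aryl-λ3-iodane and the tethered tertiary OH attacks the ortho carbon bearing the chain (5-exo) as the iodoarene leaves, so that C5–O1 forms inside the lactamide pocket of the reagent, which alone can distinguish the two ring faces, while the para-methoxy group blocks para attack and ends as the C9 enol ether; the closest known reactions are the enantioselective oxidative spirolactonisation of phenols and naphthols bearing tethered carboxylic acids with the same C2-symmetric lactamide iodoarenes and the non-asymmetric PhI(OAc)2 spiroetherification of phenols with tethered alcohols.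

**Step 10**
Reactants: 12 (2S,5R)-9-methoxy-2,7,8,10-tetramethyl-2-[(4R,8R)-4,8,12-trimethyltridecyl]-1-oxaspiro[4.5]deca-7,9-dien-6-one
Product: 15 α-tocospiro A, via methoxy-oxirane 13 (not isolated), via six-membered α-ketol 14 (not isolated)
Conditions: DMDO (1.1 equiv), acetone/CH2Cl2, −78 → −40 °C; then H2O, PPTS (2 mol %), THF, 0 °C; then DBU (0.3 equiv), CH2Cl2, 0 °C → rt (one flask)
Reagents that add atoms: dimethyldioxirane, CC1(C)OO1; water, O
Why: DMDO epoxidises the only electron-rich alkene of 12, the C9=C10 enol ether, on the face of ring oxygen O1 (the other face is shielded by C4H2), the labile methoxy-oxirane 13 is hydrolysed to the tertiary α-ketol 14, and the oxyanion of 14 undergoes the α-ketol (acyloin) 1,2-shift in which the C5–C10 bond migrates to the C9 carbonyl, so that C10 leaves the ring as the acetyl carbon and C9 becomes the carbinol. The closest known reactions are the Rubottom-type α-hydroxylation of enol ethers with dioxiranes and the base-induced six-to-five acyloin ring contraction of humulone to the isohumulones, which creates the same ring C(OH)(acyl) unit. The cyclopentenone is closed by this 1,2-shift (C5–C9 forms as C5–C10 breaks: contraction of the six-membered ring with extrusion of C10, not an exo or endo cyclisation), driven by release of the tetrasubstituted ene-dione with two eclipsed quaternary ring carbons. C5 migrates with retention, and C9 is fixed by the geometry of the shift: without a chelating cation the oxyanion and the accepting carbonyl are anti, so C10 swings out on the face of its own oxygen (the O1 face) and the acetyl group ends cis to O1 with OH cis to C4 (9S), which should also be the more stable epimer because acetyl then faces the ether oxygen and not CH2. The step needs oxidation of the enol ether in preference to the enone and the C–H bonds (secured by its nucleophilicity at −78 °C), migration of the oxygen-bearing quaternary C5 in preference to the methyl group (higher migratory aptitude), and a shift faster than retro-aldol opening of C5–C10, which would scramble C5 (secured by a catalytic non-nucleophilic base at 0 °C and by the poor overlap of this ring bond with the C6 carbonyl π system).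

**Compound list**

1 | (2E,7R,11R)-3,7,11,15-tetramethylhexadec-2-en-1-ol (natural phytol) | OC/C=C(\C)CCC[C@H](C)CCC[C@H](C)CCCC(C)C | starting material
2 | [(2S,3S)-3-methyl-3-[(4R,8R)-4,8,12-trimethyltridecyl]oxiran-2-yl]methanol | OC[C@@H]1O[C@@]1(C)CCC[C@H](C)CCC[C@H](C)CCCC(C)C | intermediate
3 | (2R,3S)-2-(iodomethyl)-3-methyl-3-[(4R,8R)-4,8,12-trimethyltridecyl]oxirane | IC[C@@H]1O[C@@]1(C)CCC[C@H](C)CCC[C@H](C)CCCC(C)C | intermediate
4 | (3S,7R,11R)-3,7,11,15-tetramethylhexadec-1-en-3-ol | C=C[C@@](C)(O)CCC[C@H](C)CCC[C@H](C)CCCC(C)C | intermediate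
5 | 2,3,5-trimethylbenzene-1,4-diol (trimethylhydroquinone) | Cc1cc(O)c(C)c(C)c1O | starting material
6 | 4-(benzyloxy)-2,3,6-trimethylphenol | Cc1cc(OCc2ccccc2)c(C)c(C)c1O | intermediate
7 | 1-(benzyloxy)-4-methoxy-2,3,5-trimethylbenzene | COc1c(C)cc(OCc2ccccc2)c(C)c1C | intermediate
8 | 1-(benzyloxy)-2-bromo-4-methoxy-3,5,6-trimethylbenzene | COc1c(C)c(Br)c(OCc2ccccc2)c(C)c1C | intermediate
9 | 9-[(3R,7R,11R)-3-hydroxy-3,7,11,15-tetramethylhexadecyl]-9-borabicyclo[3.3.1]nonane (carbinol centre spatially as in 4; descriptor changes by CIP rank only) | B1(CC[C@@](C)(O)CCC[C@H](C)CCC[C@H](C)CCCC(C)C)C2CCCC1CCC2 | intermediate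
10 | (3S,7R,11R)-1-[2-(benzyloxy)-5-methoxy-3,4,6-trimethylphenyl]-3,7,11,15-tetramethylhexadecan-3-ol | COc1c(C)c(CC[C@@](C)(O)CCC[C@H](C)CCC[C@H](C)CCCC(C)C)c(OCc2ccccc2)c(C)c1C | intermediate
11 | 2-[(3S,7R,11R)-3-hydroxy-3,7,11,15-tetramethylhexadecyl]-4-methoxy-3,5,6-trimethylphenol | COc1c(C)c(CC[C@@](C)(O)CCC[C@H](C)CCC[C@H](C)CCCC(C)C)c(O)c(C)c1C | intermediate
12 | (2S,5R)-9-methoxy-2,7,8,10-tetramethyl-2-[(4R,8R)-4,8,12-trimethyltridecyl]-1-oxaspiro[4.5]deca-7,9-dien-6-one | COC1=C(C)[C@]2(CC[C@](C)(CCC[C@H](C)CCC[C@H](C)CCCC(C)C)O2)C(=O)C(C)=C1C | intermediate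
13 | 9,10-epoxide of 12 (9-methoxy-oxirane, oxirane oxygen on the face of O1) | CO[C@]12O[C@@]1(C)[C@]3(CC[C@](C)(CCC[C@H](C)CCC[C@H](C)CCCC(C)C)O3)C(=O)C(C)=C2C | intermediate
14 | (2S,5R,10S)-10-hydroxy-2,7,8,10-tetramethyl-2-[(4R,8R)-4,8,12-trimethyltridecyl]-1-oxaspiro[4.5]dec-7-ene-6,9-dione | C[C@@]1(O)C(=O)C(C)=C(C)C(=O)[C@@]12CC[C@](C)(CCC[C@H](C)CCC[C@H](C)CCCC(C)C)O2 | intermediate
15 | α-tocospiro A, (2S,5R,9S)-9-acetyl-9-hydroxy-2,7,8-trimethyl-2-[(4R,8R)-4,8,12-trimethyltridecyl]-1-oxaspiro[4.4]non-7-en-6-one | CC(=O)[C@]1(O)C(C)=C(C)C(=O)[C@@]12CC[C@](C)(CCC[C@H](C)CCC[C@H](C)CCCC(C)C)O2 | target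

**Step count and risks**

Total step count: 10 (side chain 3, arene 3, union and finish 4). Longest linear sequence: 7 steps (1 → 2 → 3 → 4, then steps 7–10; the arene branch is equally long).

Steps most likely to fail:

Step 9 (Proposed new method). If C–O bond formation takes place only after the iodoarene has left (free para-methoxy-stabilised phenoxenium ion), facial discrimination is lost and both C5 epimers form; the same cation can also lose its O-methyl group and collapse to the quinone. Fallback with known chemistry, setting out from 11: oxidation with PhI(OAc)2 in (CF3)2CHOH/CH2Cl2 at 0 °C (standard oxidative ortho-spiroetherification) should give 12 together with its C5 epimer, (2S,5S)-9-methoxy-2,7,8,10-tetramethyl-2-[(4R,8R)-4,8,12-trimethyltridecyl]-1-oxaspiro[4.5]deca-7,9-dien-6-one F1. The two differ as cis/trans 2,5-disubstituted tetrahydrofurans and are to be separated by preparative HPLC on silica. The unwanted epimer is returned to 11 by reductive cleavage of the α-alkoxy ketone (Zn, AcOH, rt) and oxidised again. The route is rejoined at 12.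

Step 10 (key step). Attack of the dioxirane on the other face of the enol ether, or a shift through a chelated (syn) array, would invert C9; retro-aldol opening of the C5–C10 bond under base would scramble C5; a shift of the O-methyl oxocarbenium ion before hydrolysis would trap C9 as its methyl ether. Fallback, setting out from 12: the oxidation is run as before but stopped before the base (DMDO, then wet THF/PPTS) and 14 is isolated. Its tertiary alcohol is silylated (TMSOTf, 2,6-lutidine, CH2Cl2, −78 °C) to (2S,5R,10S)-2,7,8,10-tetramethyl-2-[(4R,8R)-4,8,12-trimethyltridecyl]-10-[(trimethylsilyl)oxy]-1-oxaspiro[4.5]dec-7-ene-6,9-dione F2. F2 is treated with the bulky monodentate Lewis acid methylaluminium bis(2,6-di-tert-butyl-4-methylphenoxide) in toluene at −78 °C (organoaluminium-promoted 1,2-rearrangement of α-siloxy carbonyl compounds). The siloxy group cannot chelate and stays anti to the activated carbonyl, so C5 migrates through the same anti array without any base, and the silyl group passes to the new carbinol oxygen to give (2S,5R,9S)-9-acetyl-2,7,8-trimethyl-2-[(4R,8R)-4,8,12-trimethyltridecyl]-9-[(trimethylsilyl)oxy]-1-oxaspiro[4.4]non-7-en-6-one F3. HF·pyridine (THF, 0 °C) then gives 15.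

Step 7. Oxidative addition and transmetalation at the di-ortho-substituted, electron-rich bromide may be slow, so that protodeboronation of the alkylborane or β-hydride loss from the alkylpalladium intermediate takes over. Fallback, setting out from 4 and 8: a Heck reaction (Pd(OAc)2, P(o-tol)3, Et3N, DMF, 110 °C) on the vinyl carbinol, which has no β-hydrogen on the carbinol side, should give (1E,3S,7R,11R)-1-[2-(benzyloxy)-5-methoxy-3,4,6-trimethylphenyl]-3,7,11,15-tetramethylhexadec-1-en-3-ol F4. Hydrogenation (H2, Pd/C, EtOAc) then saturates the alkene and cleaves the benzyl ether in the same operation, so that the route is rejoined at 11 and 10 is bypassed.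

Further compounds
F1 | step 9 | (2S,5S)-9-methoxy-2,7,8,10-tetramethyl-2-[(4R,8R)-4,8,12-trimethyltridecyl]-1-oxaspiro[4.5]deca-7,9-dien-6-one | COC1=C(C)[C@@]2(CC[C@](C)(CCC[C@H](C)CCC[C@H](C)CCCC(C)C)O2)C(=O)C(C)=C1C
F2 | step 10 | (2S,5R,10S)-2,7,8,10-tetramethyl-2-[(4R,8R)-4,8,12-trimethyltridecyl]-10-[(trimethylsilyl)oxy]-1-oxaspiro[4.5]dec-7-ene-6,9-dione | C[C@@]1(O[Si](C)(C)C)C(=O)C(C)=C(C)C(=O)[C@@]12CC[C@](C)(CCC[C@H](C)CCC[C@H](C)CCCC(C)C)O2
F3 | step 10 | (2S,5R,9S)-9-acetyl-2,7,8-trimethyl-2-[(4R,8R)-4,8,12-trimethyltridecyl]-9-[(trimethylsilyl)oxy]-1-oxaspiro[4.4]non-7-en-6-one | CC(=O)[C@]1(O[Si](C)(C)C)C(C)=C(C)C(=O)[C@@]12CC[C@](C)(CCC[C@H](C)CCC[C@H](C)CCCC(C)C)O2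
F4 | step 7 | (1E,3S,7R,11R)-1-[2-(benzyloxy)-5-methoxy-3,4,6-trimethylphenyl]-3,7,11,15-tetramethylhexadec-1-en-3-ol | COc1c(C)c(/C=C/[C@@](C)(O)CCC[C@H](C)CCC[C@H](C)CCCC(C)C)c(OCc2ccccc2)c(C)c1C
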